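**Plan**
Ring A is numbered C1 (methyl), C2 (OH), C3 (acyl), C4 (OH), C5 (carries the methine), C6 (OH). Its acyl carbon C3 lies between two oxygenated carbons, which is the pattern left by a 1-alkoxy-1,3-bis(silyloxy)diene (C5–C6–C1–C2) adding to a 1-alkoxyalk-1-yn-3-one (C4–C3).
Retrosynthesis: the ethyl ether at C4 is cleaved last. Ring A is cut at C4–C5 and C2–C3 into a tris-silylated diene (carrying the stereocentre and ring B) and 1-ethoxy-5-phenylpent-1-yn-3-one. The diene is cut at the ketone–C(Me) bond (Claisen), then at the stereocentre–ring B bond (Michael addition of syncarpic acid to an enal).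
Forward: isovaleraldehyde → enal → organocatalytic Michael addition/hemiacetal → enol lactone → ring opening with methyl propanoate enolate → two silylations → diene. Ring B is present from the second step; ring A is closed in the ninth step; de-ethylation ends the route.
Stereochemistry: the single stereocentre is set by iminium catalysis with (R)-diphenylprolinol silyl ether (Si-face attack on the E-enal) and is carried through unchanged. The catalyst enantiomer was assigned from the steric-shielding model, not from a measured result.

Key step: step 9

Remark: syncarpic acid and ethoxyacetylene (hexane solution) are taken as purchasable; ring B of the target is one of two interconverting enol forms, so the methine carbon is the only stereocentre.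

**Step 1**
Reactants: 1 3-methylbutanal (isovaleraldehyde); 2 (triphenylphosphoranylidene)acetaldehyde
Product: 3 (E)-5-methylhex-2-enal
Conditions: toluene, 80 °C
Reagents that add atoms: none
Why: Wittig olefination with the stabilised formyl ylide is E-selective and should stop mainly at the enal, because the conjugated product aldehyde is less electrophilic than the saturated one.

**Step 2**
Reactants: 3 (E)-5-methylhex-2-enal; 4 syncarpic acid (2,2,4,4-tetramethylcyclohexane-1,3,5-trione)
Product: 6 (4S)-2-hydroxy-6,6,8,8-tetramethyl-4-(2-methylpropyl)-3,4-dihydro-2H-chromene-5,7(6H,8H)-dione (lactol; both anomers), via open-chain Michael aldehyde 5 (not isolated)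
Conditions: (R)-α,α-diphenylprolinol trimethylsilyl ether (10 mol %), CH2Cl2, 0 °C → rt
Reagents that add atoms: none
Why: Iminium-ion-catalysed Michael addition of a cyclic 1,3-dicarbonyl to an enal (Jørgensen–Hayashi catalysis) sets the stereocentre, since the diphenyl(silyloxy)methyl group of the (R)-catalyst shields the Re face of C3 of the s-trans E-iminium ion, the enol carbon of 4 adds to the Si face to give the S configuration, and the freed aldehyde is trapped as the cyclic hemiacetal.

**Step 3**
Reactants: 6 lactol
Product: 7 (4S)-6,6,8,8-tetramethyl-4-(2-methylpropyl)-3,4-dihydro-2H-chromene-2,5,7(6H,8H)-trione (enol lactone)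
Conditions: TEMPO (20 mol %), PhI(OAc)2 (1.5 equiv), CH2Cl2, rt
Reagents that add atoms: none
Why: Oxoammonium-mediated (TEMPO/PhI(OAc)2) oxidation of a lactol to the lactone is mild and non-basic, and should leave the vinylogous ester and the non-enolisable C4 stereocentre untouched.

**Step 4**
Reactants: 7 enol lactone; 8 methyl propanoate
Product: 10 methyl (5S)-5-(2-hydroxy-3,3,5,5-tetramethyl-4,6-dioxocyclohex-1-en-1-yl)-2,7-dimethyl-3-oxooctanoate (epimers at C2; in equilibrium with its cyclic hemiketal), via methyl propanoate lithium enolate 9 (not isolated)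
Conditions: 8 (3.2 equiv), LiN(iPr)2 (3.0 equiv), THF, −78 °C; then 7, −78 → −40 °C; cold 1 M HCl
Reagents that add atoms: none
Why: In this crossed Claisen condensation the ester enolate should attack the lactone carbonyl, an unhindered enol ester whose leaving group is the stabilised trione enolate, and the β-ketoester formed is deprotonated at once, which prevents a second addition and leaves the stereocentre (β to the reacting carbonyl) untouched.

**Step 5**
Reactants: 10 β-ketoester
Product: 11 methyl (5S)-2,7-dimethyl-5-[3,3,5,5-tetramethyl-4,6-dioxo-2-(trimethylsilyloxy)cyclohex-1-en-1-yl]-3-(trimethylsilyloxy)oct-2-enoate (E/Z mixture at C2=C3)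
Conditions: Me3SiCl (3 equiv), Et3N (3.5 equiv), toluene, rt; filtration under argon
Reagents that add atoms: chlorotrimethylsilane, C[Si](C)(C)Cl
Why: Silyl enol ether formation with Et3N/Me3SiCl is the standard first stage of Chan–Brassard diene synthesis, and it also caps the acidic ring B enol, removing the proton that would quench a ketene acetal and blocking retro-Michael loss of ring B.

**Step 6**
Reactants: 11 bis-silyl enoate
Product: 13 (3Z,5S)-1-methoxy-2,7-dimethyl-5-[3,3,5,5-tetramethyl-4,6-dioxo-2-(trimethylsilyloxy)cyclohex-1-en-1-yl]-1,3-bis(trimethylsilyloxy)octa-1,3-diene, via lithium dienolate 12 (not isolated)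
Conditions: LiN(iPr)2 (1.3 equiv), THF, −78 °C; Me3SiCl (1.5 equiv), −78 °C → rt; hexane, filtration, used crude
Reagents that add atoms: chlorotrimethylsilane, C[Si](C)(C)Cl
Why: Kinetic γ-deprotonation of a 3-silyloxy-enoate and O-silylation of the dienolate is the standard second stage of 1-alkoxy-1,3-bis(silyloxy)diene synthesis; allylic strain with the C2 methyl group should place the side chain cis to the silyloxy group (3Z), and the stereocentre bears no acidic hydrogen.

**Step 7**
Reactants: 14 3-phenylpropanoyl chloride
Product: 15 N-methoxy-N-methyl-3-phenylpropanamide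
Conditions: MeNHOMe·HCl, Et3N, CH2Cl2, 0 °C → rt
Reagents that add atoms: N,O-dimethylhydroxylamine hydrochloride, CNOC.Cl
Why: N-Acylation of N,O-dimethylhydroxylamine by an acid chloride is the routine preparation of a Weinreb amide.

**Step 8**
Reactants: 15 N-methoxy-N-methyl-3-phenylpropanamide; 16 ethoxyethyne (ethoxyacetylene)
Product: 18 1-ethoxy-5-phenylpent-1-yn-3-one, via lithium ethoxyacetylide 17 (not isolated)
Conditions: n-BuLi, THF, −78 °C; then 15, −78 → −20 °C; cold aq. NH4Cl; chromatography on Et3N-deactivated silica
Reagents that add atoms: none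
Why: In the Weinreb ketone synthesis the lithium acetylide adds only once because the chelated tetrahedral intermediate persists until the buffered quench, which also spares the acid-sensitive ynol ether.

**Step 9**
Reactants: 13 tris-silyl diene; 18 1-ethoxy-5-phenylpent-1-yn-3-one
Product: 21 2-[(1S)-1-[2-ethoxy-4,6-dihydroxy-5-methyl-3-(3-phenylpropanoyl)phenyl]-3-methylbutyl]-3-hydroxy-4,4,6,6-tetramethylcyclohex-2-ene-1,5-dione (the 4-O-ethyl ether of the target), via cyclohexadiene cycloadduct 19 (not isolated), via silylated arene 20 (not isolated)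
Conditions: toluene (concentrated), 70 °C, sealed under argon; then 1 M HCl, THF, 0 °C → rt
Reagents that add atoms: none
Why: Proposed new method: the nucleophilic diene terminus C4 of 13 adds to the ethoxy-bearing β-carbon of the push–pull ynone 18 and the ketene-acetal carbon C1 bonds to the α-carbon, as an asynchronous [4+2] cycloaddition or as a Mukaiyama–Michael addition whose allenolate closes onto the silyloxycarbenium ion, giving the 1,4-cyclohexadiene 19, whose mixed methyl silyl ketal loses methoxytrimethylsilane to a 4H-cyclohexadienone that tautomerises to the phenol 20 before the acid work-up removes the remaining silyl groups. The closest known reaction type is the Diels–Alder/aromatisation of Chan–Brassard 1-alkoxy-1,3-bis(silyloxy)dienes with propiolates and alkynyl ketones to resorcinols; what has not been shown is a 1-alkoxyalk-1-yn-3-one as the two-carbon partner, which here brings in the third ring oxygen and the acyl group together. Ring A is closed as a six-membered carbocycle by this [4+2] annulation (the C4–C5 and C2–C3 bonds of the target) and no stereocentre is created, because the two sp3 ring carbons of 19 become aromatic. The step needs regioselectivity, which the matched polarisation of the ketene acetal (nucleophilic at its γ-terminus) and of the ynone (electrophilic at the oxygen-bearing β-carbon) should secure, and loss of the methoxy group in preference to the silyloxy group, which follows because the O–Si bond is the weak link of the ketal. The 3Z enol silane keeps the branched side chain on the outside of the s-cis diene, the silyl cap on ring B removes the one acidic proton of the substrate, and 70 °C stays below the retro-ene fragmentation of the ethyl ynol ether. The existing stereocentre is a spectator, since it bears no enolisable hydrogen and ring B cannot be expelled while its enol is silylated.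

**Step 10**
Reactants: 21 4-O-ethyl ether of the target
Product: 22 3-hydroxy-4,4,6,6-tetramethyl-2-[(1S)-3-methyl-1-[2,4,6-trihydroxy-3-methyl-5-(3-phenylpropanoyl)phenyl]butyl]cyclohex-2-ene-1,5-dione (CNP0188786.1)
Conditions: BCl3 (5 equiv), CH2Cl2, −78 → 0 °C; then H2O
Reagents that add atoms: none
Why: Chelation-assisted dealkylation of an aryl ether ortho to a ketone by BCl3 (boron bridges carbonyl and ether oxygen, chloride removes the ethyl group) is a standard selective ether cleavage, and at low temperature without base the benzylic stereocentre should not ionise.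

**Compound list**
1 | 3-methylbutanal (isovaleraldehyde) | CC(C)CC=O | starting material
2 | (triphenylphosphoranylidene)acetaldehyde | O=CC=P(c1ccccc1)(c1ccccc1)c1ccccc1 | starting material
3 | (E)-5-methylhex-2-enal | CC(C)C/C=C/C=O | intermediate
4 | syncarpic acid (2,2,4,4-tetramethylcyclohexane-1,3,5-trione) | CC1(C)C(=O)CC(=O)C(C)(C)C1=O | starting material
5 | (3S)-3-(2-hydroxy-3,3,5,5-tetramethyl-4,6-dioxocyclohex-1-en-1-yl)-5-methylhexanal | O=CC[C@H](CC(C)C)C1=C(O)C(C)(C)C(=O)C(C)(C)C1=O | intermediate
6 | (4S)-2-hydroxy-6,6,8,8-tetramethyl-4-(2-methylpropyl)-3,4-dihydro-2H-chromene-5,7(6H,8H)-dione | OC1C[C@H](CC(C)C)C2=C(O1)C(C)(C)C(=O)C(C)(C)C2=O | intermediate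
7 | (4S)-6,6,8,8-tetramethyl-4-(2-methylpropyl)-3,4-dihydro-2H-chromene-2,5,7(6H,8H)-trione | O=C1C[C@H](CC(C)C)C2=C(O1)C(C)(C)C(=O)C(C)(C)C2=O | intermediate
8 | methyl propanoate | CCC(=O)OC | starting material
9 | lithium enolate of methyl propanoate | CC=C([O-])OC.[Li+] | intermediate
10 | methyl (5S)-5-(2-hydroxy-3,3,5,5-tetramethyl-4,6-dioxocyclohex-1-en-1-yl)-2,7-dimethyl-3-oxooctanoate | COC(=O)C(C)C(=O)C[C@H](CC(C)C)C1=C(O)C(C)(C)C(=O)C(C)(C)C1=O | intermediate
11 | methyl (5S)-2,7-dimethyl-5-[3,3,5,5-tetramethyl-4,6-dioxo-2-(trimethylsilyloxy)cyclohex-1-en-1-yl]-3-(trimethylsilyloxy)oct-2-enoate | COC(=O)C(C)=C(O[Si](C)(C)C)C[C@H](CC(C)C)C1=C(O[Si](C)(C)C)C(C)(C)C(=O)C(C)(C)C1=O | intermediate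
12 | lithium dienolate of 11 (lithium (3Z,5S)-1-methoxy-2,7-dimethyl-5-[3,3,5,5-tetramethyl-4,6-dioxo-2-(trimethylsilyloxy)cyclohex-1-en-1-yl]-3-(trimethylsilyloxy)octa-1,3-dien-1-olate) | COC([O-])=C(C)/C(O[Si](C)(C)C)=C/[C@H](CC(C)C)C1=C(O[Si](C)(C)C)C(C)(C)C(=O)C(C)(C)C1=O.[Li+] | intermediate
13 | (3Z,5S)-1-methoxy-2,7-dimethyl-5-[3,3,5,5-tetramethyl-4,6-dioxo-2-(trimethylsilyloxy)cyclohex-1-en-1-yl]-1,3-bis(trimethylsilyloxy)octa-1,3-diene | COC(O[Si](C)(C)C)=C(C)/C(O[Si](C)(C)C)=C/[C@H](CC(C)C)C1=C(O[Si](C)(C)C)C(C)(C)C(=O)C(C)(C)C1=O | intermediate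
14 | 3-phenylpropanoyl chloride | O=C(Cl)CCc1ccccc1 | starting material
15 | N-methoxy-N-methyl-3-phenylpropanamide | CON(C)C(=O)CCc1ccccc1 | intermediate
16 | ethoxyethyne (ethoxyacetylene) | CCOC#C | starting material
17 | lithium ethoxyacetylide | CCOC#[C-].[Li+] | intermediate
18 | 1-ethoxy-5-phenylpent-1-yn-3-one | CCOC#CC(=O)CCc1ccccc1 | intermediate
19 | 1-[2-ethoxy-6-methoxy-5-methyl-3-[(1S)-3-methyl-1-[3,3,5,5-tetramethyl-4,6-dioxo-2-(trimethylsilyloxy)cyclohex-1-en-1-yl]butyl]-4,6-bis(trimethylsilyloxy)cyclohexa-1,4-dien-1-yl]-3-phenylpropan-1-one (diastereomers at the two sp3 ring carbons) | CCOC1=C(C(=O)CCc2ccccc2)C(OC)(O[Si](C)(C)C)C(C)=C(O[Si](C)(C)C)C1[C@H](CC(C)C)C3=C(O[Si](C)(C)C)C(C)(C)C(=O)C(C)(C)C3=O | intermediate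
20 | 1-[2-ethoxy-6-hydroxy-5-methyl-3-[(1S)-3-methyl-1-[3,3,5,5-tetramethyl-4,6-dioxo-2-(trimethylsilyloxy)cyclohex-1-en-1-yl]butyl]-4-(trimethylsilyloxy)phenyl]-3-phenylpropan-1-one | CCOc1c(C(=O)CCc2ccccc2)c(O)c(C)c(O[Si](C)(C)C)c1[C@H](CC(C)C)C1=C(O[Si](C)(C)C)C(C)(C)C(=O)C(C)(C)C1=O | intermediate
21 | 2-[(1S)-1-[2-ethoxy-4,6-dihydroxy-5-methyl-3-(3-phenylpropanoyl)phenyl]-3-methylbutyl]-3-hydroxy-4,4,6,6-tetramethylcyclohex-2-ene-1,5-dione | CCOc1c(C(=O)CCc2ccccc2)c(O)c(C)c(O)c1[C@H](CC(C)C)C1=C(O)C(C)(C)C(=O)C(C)(C)C1=O | intermediate
22 | 3-hydroxy-4,4,6,6-tetramethyl-2-[(1S)-3-methyl-1-[2,4,6-trihydroxy-3-methyl-5-(3-phenylpropanoyl)phenyl]butyl]cyclohex-2-ene-1,5-dione | Cc1c(O)c(C(=O)CCc2ccccc2)c(O)c([C@H](CC(C)C)C2=C(O)C(C)(C)C(=O)C(C)(C)C2=O)c1O | target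

**Step count**
Total: 10 steps. Longest linear sequence: 8 steps (1, 2, 3, 4, 5, 6, 9, 10); steps 7 and 8 form the side branch.

**Steps most likely to fail**

Step 9 (the new annulation). The alkoxy group deactivates the ynone, so addition to the hindered diene terminus may be slow. The diene would then be lost by desilylation and the ynone by retro-ene fragmentation, or a Michael adduct could form and fail to close. The fallback uses known chemistry and gives up the annulation; it sets out from 14, 4 and 1 and comes back to the route at 22. Friedel–Crafts acylation of commercial 2-methylbenzene-1,3,5-triol with 14 (AlCl3, nitrobenzene) would give 1-(2,4,6-trihydroxy-3-methylphenyl)-3-phenylpropan-1-one F1. Knoevenagel condensation of 4 with 1 under amine catalysis would give 2-(3-methylbutylidene)-4,4,6,6-tetramethylcyclohexane-1,3,5-trione F2. Friedel–Crafts-type Michael addition of the one free ring carbon of F1 to F2, the established way of joining acylphloroglucinols to syncarpic acid units, would give 22 directly. The S enantiomer would be secured by running this addition under a chiral Lewis acid such as the lithium aluminium binaphtholate LiAl(BINOL)2, or, if selectivity is insufficient, by separation on a chiral stationary phase.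

Step 6. Deprotonation of the γ-methylene next to the branched stereocentre may be slow, so that the amide base attacks silicon or the ester instead, and the silyl groups of 11 may be lost to moisture during its isolation. The fallback sets out from 10 and comes back at 13. It replaces the lithium dienolate by soft enolisation: Me3SiOTf/Et3N in Et2O at 0 °C, a known one-flask entry to 1,3-bis(silyloxy)dienes from β-ketoesters (O-silylation to silyloxycarbenium ions, then deprotonation by the amine). No strong base is used and 11 is not isolated; this fallback makes no compound outside the list (F0).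

Step 2. The acidic trione may protonate or desilylate the aminocatalyst, giving slow turnover and poor facial selectivity, and a Knoevenagel/oxa-electrocyclisation pathway may compete. The fallback sets out from 3 and 4 and comes back at 7. It changes the activation mode to N-heterocyclic carbene oxidative catalysis: a chiral aminoindanol-derived triazolium salt, a base and 3,3′,5,5′-tetra-tert-butyldiphenoquinone would convert 3 into an α,β-unsaturated acyl azolium, to which 4 adds by Michael addition and lactonisation. This is a known enantioselective route from enals and cyclic 1,3-diones to dihydropyranones. It would give lactone 7 directly, without the lactol or its oxidation, with the catalyst enantiomer chosen for the 4S product; it makes no compound outside the list (F0).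

**Further compounds**
F1 | step 9 | 1-(2,4,6-trihydroxy-3-methylphenyl)-3-phenylpropan-1-one | Cc1c(O)cc(O)c(C(=O)CCc2ccccc2)c1O
F2 | step 9 | 2-(3-methylbutylidene)-4,4,6,6-tetramethylcyclohexane-1,3,5-trione | CC(C)CC=C1C(=O)C(C)(C)C(=O)C(C)(C)C1=O
F0 | step 6 | none | none
F0 | step 2 | none | none
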